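Ring A is made last. Its 1,3,5-oxygen pattern (O1 on C8a, the C5 and C7 hydroxyls) around the C8 ketone maps onto a β-keto ester bis(silyl enol ether) and an alkoxy ynone, so one formal [4+2] benzannulation forges C4a–C8a and C7–C8, aromatises by loss of methanol and delivers the three oxygens differentiated (two phenols, O1 as a tert-butyl ether) with the C8 acyl group in place. The diene carries the preset C4 stereocentre, ring B as its benzyl ether and the future C2–C3 arm as a silyl-protected hydroxyethyl group; it stems from a catalytic asymmetric conjugate addition. O1 is then unveiled alone and the lactone closed oxidatively.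

Key step: step 9

Remark on numbering and configuration: locants O1–C8a follow chroman-2-one numbering (ring A = C4a–C8a, ring B = the aryl group on C4); the target is 4S, and the same spatial arrangement is R in lactone 3 and diene 11 because the substituent ranking changes.
Remark on supply: tert-butoxyethyne 14 is taken as purchasable; the enol ether geometries of 9–11 are drawn as expected, and only the 4Z geometry of 11 matters.

Step 1
Reactants: 1 4-(benzyloxy)phenylboronic acid; 2 5,6-dihydro-2H-pyran-2-one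
Product: 3 (4R)-4-[4-(benzyloxy)phenyl]oxan-2-one
Conditions: [Rh(acac)(C2H4)2] (3 mol %), (R)-BINAP (3.3 mol %), 1 (2.5 equiv), 1,4-dioxane/H2O 10:1, 100 °C
Reagents that add atoms: none
Why: Hayashi–Miyaura rhodium-catalysed asymmetric 1,4-addition, in which the aryl–rhodium/(R)-BINAP complex inserts the lactone alkene from one enantioface (the S ligand is known to give the S series with cyclic enones and unsaturated lactones), so the R ligand should set the 4R centre that becomes C4 of the target.

Step 2
Reactants: 3 (4R)-4-[4-(benzyloxy)phenyl]oxan-2-one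
Product: 4 (3R)-3-[4-(benzyloxy)phenyl]-5-hydroxy-N-methoxy-N-methylpentanamide
Conditions: MeNHOMe·HCl, i-PrMgCl, THF, −20 → 0 °C; aq. NH4Cl; crude product used at once
Reagents that add atoms: N,O-dimethylhydroxylamine hydrochloride, CNOC.Cl
Why: Weinreb amide formation by aminolysis of the lactone with the chloromagnesium amide opens the ring at low temperature without touching the β-stereocentre, and immediate use of the crude hydroxy amide prevents its closing back to 3.

Step 3
Reactants: 4 (3R)-3-[4-(benzyloxy)phenyl]-5-hydroxy-N-methoxy-N-methylpentanamide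
Product: 5 (3R)-3-[4-(benzyloxy)phenyl]-5-[(tert-butyldimethylsilyl)oxy]-N-methoxy-N-methylpentanamide
Conditions: TBSCl, imidazole, DMF, 0 → 23 °C
Reagents that add atoms: tert-butyldimethylsilyl chloride, CC(C)(C)[Si](C)(C)Cl
Why: Standard imidazole-promoted silylation of a primary alcohol blocks relactonisation and installs an ether that tolerates ester enolates and lithium amides.

Step 4
Reactants: 5 (3R)-3-[4-(benzyloxy)phenyl]-5-[(tert-butyldimethylsilyl)oxy]-N-methoxy-N-methylpentanamide; 6 methyl acetate
Product: 8 methyl (5R)-5-[4-(benzyloxy)phenyl]-7-[(tert-butyldimethylsilyl)oxy]-3-oxoheptanoate, via lithium enolate of methyl acetate 7 (not isolated)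
Conditions: LiN(i-Pr)2 (3 equiv), 6 (3 equiv), THF, −78 °C; then 5, −78 → −40 °C; aq. NH4Cl
Reagents that add atoms: none
Why: Crossed Claisen-type acylation of an ester enolate by a Weinreb amide, where the chelated tetrahedral adduct prevents over-addition and gives the β-keto ester on quench, the stereocentre being β to the new ketone and therefore not epimerisable.

Step 5
Reactants: 8 methyl (5R)-5-[4-(benzyloxy)phenyl]-7-[(tert-butyldimethylsilyl)oxy]-3-oxoheptanoate
Product: 9 methyl (2Z,5R)-5-[4-(benzyloxy)phenyl]-7-[(tert-butyldimethylsilyl)oxy]-3-[(trimethylsilyl)oxy]hept-2-enoate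
Conditions: TMSCl, Et3N, toluene, 23 °C; filtration under argon, used crude
Reagents that add atoms: chlorotrimethylsilane, C[Si](C)(C)Cl
Why: O-Silylation of the enolised β-keto ester is the standard first stage of 1,3-bis(silyloxy)diene preparation, and the geometry of this enol ether (drawn Z) is lost in step 6.

Step 6
Reactants: 9 methyl (2Z,5R)-5-[4-(benzyloxy)phenyl]-7-[(tert-butyldimethylsilyl)oxy]-3-[(trimethylsilyl)oxy]hept-2-enoate
Product: 11 tert-butyl{[(3R,4Z,6Z)-3-[4-(benzyloxy)phenyl]-7-methoxy-5,7-bis(trimethylsilyloxy)hepta-4,6-dien-1-yl]oxy}dimethylsilane, via γ-lithiated dienolate 10 (not isolated)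
Conditions: LiN(i-Pr)2 (1.2 equiv), THF, −78 °C; TMSCl, −78 → 0 °C; pentane, filtration, used crude
Reagents that add atoms: chlorotrimethylsilane, C[Si](C)(C)Cl
Why: Kinetic γ-deprotonation of the vinylogous ester and O-silylation of the extended enolate is the standard second stage for 4-substituted 1-methoxy-1,3-bis(silyloxy)dienes, which should form with the 4-substituent outside the s-cis diene (4Z), and the C3 hydrogen is not acidic, so the stereocentre is kept.

Step 7
Reactants: 12 3-phenylpropanoyl chloride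
Product: 13 N-methoxy-N-methyl-3-phenylpropanamide
Conditions: MeNHOMe·HCl, Et3N (2.2 equiv), CH2Cl2, 0 → 23 °C
Reagents that add atoms: N,O-dimethylhydroxylamine hydrochloride, CNOC.Cl
Why: N-Acylation of N,O-dimethylhydroxylamine by an acid chloride is the routine Weinreb amide synthesis.

Step 8
Reactants: 13 N-methoxy-N-methyl-3-phenylpropanamide; 14 tert-butoxyethyne
Product: 16 1-tert-butoxy-5-phenylpent-1-yn-3-one, via lithium tert-butoxyacetylide 15 (not isolated)
Conditions: n-BuLi, THF, −78 °C; then 13, −78 → −30 °C; cold aq. NH4Cl, rapid extraction, stored cold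
Reagents that add atoms: none
Why: Weinreb ketone synthesis with a lithiated ynol ether, where the chelated adduct survives until the cold quench so that a single addition gives the alkoxy ynone, and the low temperature spares the acid- and heat-sensitive tert-butyl ynol ether.

Step 9
Reactants: 11 tert-butyl{[(3R,4Z,6Z)-3-[4-(benzyloxy)phenyl]-7-methoxy-5,7-bis(trimethylsilyloxy)hepta-4,6-dien-1-yl]oxy}dimethylsilane; 16 1-tert-butoxy-5-phenylpent-1-yn-3-one
Product: 19 1-[2-tert-butoxy-3-{(1S)-1-[4-(benzyloxy)phenyl]-3-[(tert-butyldimethylsilyl)oxy]propyl}-4,6-dihydroxyphenyl]-3-phenylpropan-1-one, via cyclohexa-1,4-diene cycloadduct 17 (not isolated), via bis(trimethylsilyl) aryl ether 18 (not isolated)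
Conditions: 16 (2 equiv), toluene (1 M), 0 → 40 °C, argon; then citric acid (aq.), THF, 0 °C
Reagents that add atoms: none
Why: Proposed new method: the substituted diene terminus of 11 (future C4a) should add to the ketone-β, tert-butoxy-bearing alkyne carbon of 16 (future C8a) and the allenolate α-carbon (future C8) should close onto the ketene acetal carbon (future C7), either as one asynchronous [4+2] event or as a Mukaiyama–Michael addition followed by ion-pair collapse, after which 1,4-elimination of methanol from 17 (methoxy on C7, hydrogen on C4a) gives arene 18 and dilute acid removes the two aryl trimethylsilyl groups. The closest known reaction type is the Diels–Alder benzannulation of 1-methoxy-1,3-bis(trimethylsilyloxy)buta-1,3-dienes with acetylenic esters and ketones to resorcinols; the extensions are the β-alkoxy (push–pull) ynone and the branched substituent on the diene terminus. Ring A closes as a six-membered carbocycle by intermolecular [4+2] cycloaddition that forms C4a–C8a and C7–C8, not by cyclisation of a tethered chain. No stereocentre is created in 19: the two sp3 ring carbons of 17 are erased on aromatisation, and the side-chain centre set in step 1 is neither acidic nor allylically transposable in 11, 17 or 19. The step needs regioselectivity (substituted terminus to the alkoxy carbon) and periselectivity (closure at the ketene acetal carbon and not aldol closure of future C6 onto the ketone, which would give a salicylate); polarity matching of the most nucleophilic diene terminus with the ynone β-carbon secures the first, Lewis-acid-free conditions that keep the ketene acetal intact secure the second, and the 40 °C ceiling avoids retro-ene loss of 2-methylpropene from the ynol ether.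

Step 10
Reactants: 19 1-[2-tert-butoxy-3-{(1S)-1-[4-(benzyloxy)phenyl]-3-[(tert-butyldimethylsilyl)oxy]propyl}-4,6-dihydroxyphenyl]-3-phenylpropan-1-one
Product: 20 1-[4,6-bis(benzyloxy)-2-tert-butoxy-3-{(1S)-1-[4-(benzyloxy)phenyl]-3-[(tert-butyldimethylsilyl)oxy]propyl}phenyl]-3-phenylpropan-1-one
Conditions: BnBr (4 equiv), K2CO3, n-Bu4NI (cat.), DMF, 60 °C
Reagents that add atoms: benzyl bromide, BrCc1ccccc1
Why: Williamson O-benzylation of both phenols (warm DMF for the ketone-chelated C7 hydroxyl) blocks the C5 oxygen, so that only O1, still a base-stable tert-butyl ether, can later close the lactone.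

Step 11
Reactants: 20 1-[4,6-bis(benzyloxy)-2-tert-butoxy-3-{(1S)-1-[4-(benzyloxy)phenyl]-3-[(tert-butyldimethylsilyl)oxy]propyl}phenyl]-3-phenylpropan-1-one
Product: 21 1-[4,6-bis(benzyloxy)-3-{(1S)-1-[4-(benzyloxy)phenyl]-3-hydroxypropyl}-2-hydroxyphenyl]-3-phenylpropan-1-one
Conditions: CF3CO2H/CH2Cl2 1:4, H2O (5 equiv), 0 → 23 °C; then NaHCO3, MeOH/H2O
Reagents that add atoms: none
Why: Acidolysis cleaves the aryl tert-butyl ether (ionisation to the tert-butyl cation, eased by the ortho acyl group and steric compression) and the primary silyl ether together, while aryl benzyl ethers should persist at this acid strength, the wet medium and the bicarbonate–methanol work-up deliver the primary alcohol free, and C4 has no pathway to epimerise.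

Step 12
Reactants: 21 1-[4,6-bis(benzyloxy)-3-{(1S)-1-[4-(benzyloxy)phenyl]-3-hydroxypropyl}-2-hydroxyphenyl]-3-phenylpropan-1-one
Product: 24 (4S)-5,7-bis(benzyloxy)-4-[4-(benzyloxy)phenyl]-8-(3-phenylpropanoyl)-3,4-dihydro-2H-chromen-2-one, via hydroxy aldehyde 22 (not isolated), via lactol 23 (not isolated)
Conditions: [C5H5NH][CrO3Cl] (pyridinium chlorochromate, 3 equiv), powdered 4 Å molecular sieves, CH2Cl2, 23 °C
Reagents that add atoms: none
Why: Oxidative lactonisation, in which the hexavalent chromium reagent oxidises the primary alcohol to aldehyde 22, the neighbouring O1 phenol traps it as six-membered lactol 23 and a second oxidation gives the lactone, closure being possible only at O1 because the C5 and C7 oxygens are benzylated.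

Step 13
Reactants: 24 (4S)-5,7-bis(benzyloxy)-4-[4-(benzyloxy)phenyl]-8-(3-phenylpropanoyl)-3,4-dihydro-2H-chromen-2-one
Product: 25 (4S)-5,7-dihydroxy-4-(4-hydroxyphenyl)-8-(3-phenylpropanoyl)-3,4-dihydro-2H-chromen-2-one
Conditions: H2 (1 atm), Pd/C (10 %), EtOAc, 23 °C
Reagents that add atoms: none
Why: Hydrogenolysis of the three aryl benzyl ethers over palladium on carbon in a neutral, non-nucleophilic solvent leaves the aryl lactone, the hydrogen-bonded aryl ketone and the C4 stereocentre untouched.

Compound list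
1 | 4-(benzyloxy)phenylboronic acid | OB(O)c1ccc(OCc2ccccc2)cc1 | starting material
2 | 5,6-dihydro-2H-pyran-2-one | O=C1C=CCCO1 | starting material
3 | (4R)-4-[4-(benzyloxy)phenyl]oxan-2-one | O=C1C[C@H](c2ccc(OCc3ccccc3)cc2)CCO1 | intermediate
4 | (3R)-3-[4-(benzyloxy)phenyl]-5-hydroxy-N-methoxy-N-methylpentanamide | CON(C)C(=O)C[C@H](c1ccc(OCc2ccccc2)cc1)CCO | intermediate
5 | (3R)-3-[4-(benzyloxy)phenyl]-5-[(tert-butyldimethylsilyl)oxy]-N-methoxy-N-methylpentanamide | CON(C)C(=O)C[C@H](c1ccc(OCc2ccccc2)cc1)CCO[Si](C)(C)C(C)(C)C | intermediate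
6 | methyl acetate | COC(C)=O | starting material
7 | lithium enolate of methyl acetate (lithium 1-methoxyethenolate) | [Li]OC(=C)OC | intermediate (not isolated)
8 | methyl (5R)-5-[4-(benzyloxy)phenyl]-7-[(tert-butyldimethylsilyl)oxy]-3-oxoheptanoate | COC(=O)CC(=O)C[C@H](c1ccc(OCc2ccccc2)cc1)CCO[Si](C)(C)C(C)(C)C | intermediate
9 | methyl (2Z,5R)-5-[4-(benzyloxy)phenyl]-7-[(tert-butyldimethylsilyl)oxy]-3-[(trimethylsilyl)oxy]hept-2-enoate | COC(=O)/C=C(\O[Si](C)(C)C)C[C@H](c1ccc(OCc2ccccc2)cc1)CCO[Si](C)(C)C(C)(C)C | intermediate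
10 | γ-lithiated dienolate of 9 (lithium ketene acetal, stereocentre R) | CC(C)(C)[Si](C)(C)OCC[C@@H](c1ccc(OCc2ccccc2)cc1)/C=C(O[Si](C)(C)C)/C=C(/OC)O[Li] | intermediate (not isolated)
11 | tert-butyl{[(3R,4Z,6Z)-3-[4-(benzyloxy)phenyl]-7-methoxy-5,7-bis(trimethylsilyloxy)hepta-4,6-dien-1-yl]oxy}dimethylsilane | CC(C)(C)[Si](C)(C)OCC[C@@H](c1ccc(OCc2ccccc2)cc1)/C=C(O[Si](C)(C)C)/C=C(/OC)O[Si](C)(C)C | intermediate (key-step precursor)
12 | 3-phenylpropanoyl chloride | O=C(Cl)CCc1ccccc1 | starting material
13 | N-methoxy-N-methyl-3-phenylpropanamide | CON(C)C(=O)CCc1ccccc1 | intermediate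
14 | tert-butoxyethyne | CC(C)(C)OC#C | starting material
15 | lithium tert-butoxyacetylide | CC(C)(C)OC#C[Li] | intermediate (not isolated)
16 | 1-tert-butoxy-5-phenylpent-1-yn-3-one | CC(C)(C)OC#CC(=O)CCc1ccccc1 | intermediate (key-step precursor)
17 | 1-[2-tert-butoxy-3-{1-[4-(benzyloxy)phenyl]-3-[(tert-butyldimethylsilyl)oxy]propyl}-6-methoxy-4,6-bis(trimethylsilyloxy)cyclohexa-1,4-dien-1-yl]-3-phenylpropan-1-one (side-chain centre unchanged, formally 1R here; ring centres C3 and C6 undefined) | COC1(O[Si](C)(C)C)C=C(O[Si](C)(C)C)C([C@@H](CCO[Si](C)(C)C(C)(C)C)c2ccc(OCc3ccccc3)cc2)C(OC(C)(C)C)=C1C(=O)CCc4ccccc4 | intermediate (not isolated)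
18 | 1-[2-tert-butoxy-3-{(1S)-1-[4-(benzyloxy)phenyl]-3-[(tert-butyldimethylsilyl)oxy]propyl}-4,6-bis(trimethylsilyloxy)phenyl]-3-phenylpropan-1-one | CC(C)(C)[Si](C)(C)OCC[C@@H](c1ccc(OCc2ccccc2)cc1)c1c(O[Si](C)(C)C)cc(O[Si](C)(C)C)c(C(=O)CCc2ccccc2)c1OC(C)(C)C | intermediate (not isolated)
19 | 1-[2-tert-butoxy-3-{(1S)-1-[4-(benzyloxy)phenyl]-3-[(tert-butyldimethylsilyl)oxy]propyl}-4,6-dihydroxyphenyl]-3-phenylpropan-1-one | CC(C)(C)[Si](C)(C)OCC[C@@H](c1ccc(OCc2ccccc2)cc1)c1c(O)cc(O)c(C(=O)CCc2ccccc2)c1OC(C)(C)C | intermediate (key-step product)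
20 | 1-[4,6-bis(benzyloxy)-2-tert-butoxy-3-{(1S)-1-[4-(benzyloxy)phenyl]-3-[(tert-butyldimethylsilyl)oxy]propyl}phenyl]-3-phenylpropan-1-one | CC(C)(C)[Si](C)(C)OCC[C@@H](c1ccc(OCc2ccccc2)cc1)c1c(OCc2ccccc2)cc(OCc2ccccc2)c(C(=O)CCc2ccccc2)c1OC(C)(C)C | intermediate
21 | 1-[4,6-bis(benzyloxy)-3-{(1S)-1-[4-(benzyloxy)phenyl]-3-hydroxypropyl}-2-hydroxyphenyl]-3-phenylpropan-1-one | OCC[C@@H](c1ccc(OCc2ccccc2)cc1)c1c(OCc2ccccc2)cc(OCc2ccccc2)c(C(=O)CCc2ccccc2)c1O | intermediate
22 | (3S)-3-[4-(benzyloxy)phenyl]-3-[2,4-bis(benzyloxy)-6-hydroxy-5-(3-phenylpropanoyl)phenyl]propanal | O=CC[C@@H](c1ccc(OCc2ccccc2)cc1)c1c(OCc2ccccc2)cc(OCc2ccccc2)c(C(=O)CCc2ccccc2)c1O | intermediate (not isolated)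
23 | 1-{(4S)-5,7-bis(benzyloxy)-4-[4-(benzyloxy)phenyl]-2-hydroxy-3,4-dihydro-2H-chromen-8-yl}-3-phenylpropan-1-one (lactol, C2 undefined) | OC1C[C@@H](c2ccc(OCc3ccccc3)cc2)c2c(OCc3ccccc3)cc(OCc3ccccc3)c(C(=O)CCc3ccccc3)c2O1 | intermediate (not isolated)
24 | (4S)-5,7-bis(benzyloxy)-4-[4-(benzyloxy)phenyl]-8-(3-phenylpropanoyl)-3,4-dihydro-2H-chromen-2-one | O=C1C[C@@H](c2ccc(OCc3ccccc3)cc2)c2c(OCc3ccccc3)cc(OCc3ccccc3)c(C(=O)CCc3ccccc3)c2O1 | intermediate
25 | (4S)-5,7-dihydroxy-4-(4-hydroxyphenyl)-8-(3-phenylpropanoyl)-3,4-dihydro-2H-chromen-2-one | O=C1C[C@@H](c2ccc(O)cc2)c2c(O)cc(O)c(C(=O)CCc3ccccc3)c2O1 | target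

Total step count: 13.
Longest linear sequence: 11 steps (steps 1–6, then 9–13, from 1 and 2); the ynone branch (steps 7 and 8) has 2 steps.

Steps most likely to fail

Step 9 (proposed new method). The alkoxy-deactivated ynone may not engage the hindered diene terminus below the temperature at which its tert-butyl ynol ether fragments, or ring closure may take the aldol course instead of closing at the ketene acetal carbon. The fallback uses known reactions only, gives up the late construction of ring A and creates C4 last by conjugate arylation; it sets out from 12 and 1 and comes back to the route at 24. Purchased 5,7-dihydroxy-2H-chromen-2-one F1 is acylated at C8 with 12 (AlCl3, nitrobenzene, 70 °C; Friedel–Crafts acylation, C8 being the usual site in 5,7-dihydroxycoumarins) to give 5,7-dihydroxy-8-(3-phenylpropanoyl)-2H-chromen-2-one F2. Both phenols are benzylated (BnBr, K2CO3, DMF) to give 5,7-bis(benzyloxy)-8-(3-phenylpropanoyl)-2H-chromen-2-one F3. Rhodium-catalysed asymmetric 1,4-addition of 1 to F3 ([Rh(acac)(C2H4)2], (S)-SEGPHOS, 1,4-dioxane/H2O, 60 °C) should then give 24, which continues with step 13. The S ligand is chosen because the R ligand gives 4R products with simple coumarins and the ranking of the C4 substituents is the same here.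

Step 12. The hexavalent chromium reagent may over-oxidise the electron-rich free phenol, or the oxidation may stall at the lactol. The fallback separates oxidation from unveiling of O1; it sets out from 20 and comes back at 24. Fluoride removes only the silyl ether (n-Bu4NF, THF, 0 °C) to give 1-[4,6-bis(benzyloxy)-2-tert-butoxy-3-{(1S)-1-[4-(benzyloxy)phenyl]-3-hydroxypropyl}phenyl]-3-phenylpropan-1-one F4. With no phenol free, the primary alcohol is oxidised to the acid (TEMPO cat., PhI(OAc)2, MeCN/H2O) to give (3S)-3-[4-(benzyloxy)phenyl]-3-[2,4-bis(benzyloxy)-6-tert-butoxy-5-(3-phenylpropanoyl)phenyl]propanoic acid F5. CF3CO2H in CH2Cl2 then cleaves the tert-butyl ether, and the liberated O1 phenol should lactonise onto the acid to give 24.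

Step 8. During quench and isolation the liberated N,O-dimethylhydroxylamine may add in conjugate fashion to the ynone, or the ynol ether may be hydrated by acid. The fallback avoids the amide altogether; it sets out from 14 (lithiated as 15) and comes back at 16. Acetylide 15 is added to purchased 3-phenylpropanal F6 (THF, −78 °C) to give racemic 1-tert-butoxy-5-phenylpent-1-yn-3-ol F7, and neutral oxidation of this propargylic alcohol (MnO2, CH2Cl2, 23 °C) should give 16 with no amine or acid present.

Further compounds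
F1 | step 9 | 5,7-dihydroxy-2H-chromen-2-one (purchased) | O=C1C=Cc2c(O)cc(O)cc2O1
F2 | step 9 | 5,7-dihydroxy-8-(3-phenylpropanoyl)-2H-chromen-2-one | O=C1C=Cc2c(O)cc(O)c(C(=O)CCc3ccccc3)c2O1
F3 | step 9 | 5,7-bis(benzyloxy)-8-(3-phenylpropanoyl)-2H-chromen-2-one | O=C1C=Cc2c(OCc3ccccc3)cc(OCc3ccccc3)c(C(=O)CCc3ccccc3)c2O1
F4 | step 12 | 1-[4,6-bis(benzyloxy)-2-tert-butoxy-3-{(1S)-1-[4-(benzyloxy)phenyl]-3-hydroxypropyl}phenyl]-3-phenylpropan-1-one | OCC[C@@H](c1ccc(OCc2ccccc2)cc1)c1c(OCc2ccccc2)cc(OCc2ccccc2)c(C(=O)CCc2ccccc2)c1OC(C)(C)C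
F5 | step 12 | (3S)-3-[4-(benzyloxy)phenyl]-3-[2,4-bis(benzyloxy)-6-tert-butoxy-5-(3-phenylpropanoyl)phenyl]propanoic acid | OC(=O)C[C@@H](c1ccc(OCc2ccccc2)cc1)c1c(OCc2ccccc2)cc(OCc2ccccc2)c(C(=O)CCc2ccccc2)c1OC(C)(C)C
F6 | step 8 | 3-phenylpropanal (purchased) | O=CCCc1ccccc1
F7 | step 8 | 1-tert-butoxy-5-phenylpent-1-yn-3-ol (racemic) | CC(C)(C)OC#CC(O)CCc1ccccc1
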